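Two earlier flasks held the same amounts of G, 0.071 M, with L held at 3.7 mM, and differed in catalyst X: 120 µM in the green run, 190 µM in the violet run.

| flask | G | L | X | remark | time |
|---|---|---|---|---|---|
| green | 0.071 M | 3.7 mM (held) | 120 µM | run made earlier |  |
| violet | 0.071 M | 3.7 mM (held) | 190 µM | run made earlier |  |
| flask | 0.071 M | 3.7 mM (held) | 85 µM |  | 8.0 d |

| green: time / d | green: Z / % | violet: time / d | violet: Z / % |
|---|---|---|---|
| 0.833 | 99.6 | 2.50 | 99.0 |
| 1.67 | 99.4 | 5.00 | 96.8 |
| 4.00 | 97.7 | 8.00 | 95.1 |
| 10.0 | 94.6 | 10.0 | 93.5 |

(each reading ± 0.5 percentage points)

- at the start none of L is in solution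
- J is what L becomes in solution

1. how much Z there is at 8.0 d, in percent of the G charged
2. concentration of J in solution at 8.0 d, in percent of saturation

The green run shows nearly all of the charged G as Z at 0.833 d, and its later readings show Z slowly falling. A loss in proportion to the Z present is described by a single first-order constant. Whether that constant follows X can be read without a clock: both runs were read at 10.0 d, so time drops out when one loss is divided by the other. The violet run has lost 1.20 times the Z of the green run while holding 1.58 times the X, a smaller factor. With readings scattered by 0.5 percentage points, this does not show a loss proportional to X, so this reckoning averages the two runs.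

Their last readings give 0.00614 d⁻¹ for the loss constant, the share of the Z present lost per day. The flask holds 85 µM of X, less than either run, so the constant is carried beyond the X of the readings. Counting the loss from the start, with Z equal to the charge times exp(−constant × time), gives 95.2% of Z at 8.0 d.

The forecast stands higher on Z, at 95.8%, with J at 99.7% of saturation, and holds that “This loss depends only weakly on X”.

The flask gives 95.1% of Z and J at 95.8% of saturation.

    L ⇌ J, rate k1*(csat - [J]) (kL = 0.0340 min⁻¹)
    G + J + X → X + Z (k = 22000 L² mol⁻² min⁻¹)
    Z → D (k = 4.50 × 10⁻⁶ min⁻¹)
    J → Q (k = 0.00150 min⁻¹)

The neighbouring flask has the same charges as the flask but is read at 3.0 d. The same loss constant gives it 98.2% of Z. In the scheme, the half-life of Z by the conversion of Z into D alone is 110 d, longer than the time of that reading. In that flask, G is the first charge to run out, the limiting reagent, with 0% of it left. The neighbouring flask then holds 98.3% of Z and 1.73% of D, both in percent of the G charged.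

All runs are calculated for an exercise; scatter was added.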